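The numbers belong to no real substance; the run is a simulation.

The leftover I follow in this flask is the nucleophile that remains once the protic impurity has taken its share.

electrophile 0.30 M; nucleophile 0.360 M; free base 0.330 M; protic impurity 0.0900 M; time 10 d

    electrophile + nucleophile → acid set free + target (k1 = 9.72 × 10⁻⁵ L mol⁻¹ s⁻¹)
    electrophile + target → side product (k2 = 4.57 × 10⁻⁵ L mol⁻¹ s⁻¹)
    nucleophile + acid set free ⇌ protonated nucleophile, settled at all times (K3 = 3400 L mol⁻¹)
    acid set free → by-product carried off (k4 = 1.42 × 10⁻⁵ s⁻¹)
    nucleophile + protic impurity → quenched reagent (k5 = 0.00504 L mol⁻¹ s⁻¹)
    acid set free + free base ⇌ salt of the base (K6 = 101 L mol⁻¹, k6 = 2.35 × 10⁻⁴ L mol⁻¹ s⁻¹)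

- part of the electrophile that has reacted at 10 d
- share of the unused nucleophile that is free and not bound as protonated nucleophile, at 10 d

- percent here means electrophile units held: one side product counts as two
- run time (flask): 10 d

In this flask u = 0.270 M: the usable nucleophile, the charge of nucleophile less the charge of protic impurity. It comes from counting half-lives. In the first instants the quench is the fast step. With nucleophile as charged, the protic impurity has a half-life of 6.37 min, far shorter than the 0.23 d of electrophile in the making of target. So I subtract the impurity from the nucleophile at once.

In the middle, each target sets free one acid, and the nucleophile takes it. The protonation constant times nucleophile charged is 1200, more than the 33 of the salt constant times free base charged. Protonated nucleophile is therefore the resting state of the unused nucleophile. Each target costs two nucleophile, so the making of target stalls near half of u, at 0.135 M.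

The side reaction matters from early on, because with electrophile as charged the half-life of target in it, 0.59 d, is short against 10 d. Each target that goes on to side product takes one more electrophile and no nucleophile. Electrophile used can thus climb to twice the stall, which is u again, or a reach of 90.0% of the charge. Any acid that leaves the nucleophile gives some back. I commit to c a little above that reach, and to no number for fr, which needs the free acid.

The forecast gives 97.6% and 14.5%, holding that “about two nucleophile are used per target”, and its c stands higher than my reach.

The simulation gives 97.5% and 13.9% for this flask, with target at 14.0% and side product at 83.5% of the electrophile charged. So c stands 7.5 percentage points above what u reaches, while the salt of the base holds 0.0515 M and the by-product carried off 0.0255 M. In the neighbour flask charged with 0.36 M of protic impurity, u is 0 M, and 88.6% of the electrophile still stands at 10 d.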